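**Plan**
1. Retrosynthesis: both pyranones are cut at O1–C2 and C2–C3 (carbon from diethyl carbonate) and at C4–C4a and C4'–C4a' (Friedel–Crafts). This leaves a tetra-ortho-substituted biaryl made of rings A and B.
2. Enabling feature: ring A (C4a', C5', C6', C7', C8', C8a' of the 4,7-dimethoxy half) is a 5-methylresorcinol. Its C8' lies between the oxygen-bearing C7' and C8a', sits para to the C5' methyl, and carries ring B, which is the pattern a vinylketene and an aryl ynol ether produce.
3. Ring A is cut at C8a'–C8', C7'–C6' and C8a'–C4a' into 3-methylcyclobutenone and an aryl(silyloxy)acetylene, so the hindered C6–C8' bond enters as an aryl–alkyne bond. The labels C7'/C8a' and C6'/C4a' are interchangeable until the acetyl group enters.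
4. Forward: ring B comes from orcylaldehyde (etherify, homologate to the alkyne, oxidise to the silyl ynol ether). Ring A arises by benzannulation, and both pyranone rings then close in one operation.
5. Stereochemistry: there is no stereocentre, and the C6–C8' axis is not controlled.

Key step: step 6

Assumption: the SMILES carries no descriptor for the C6–C8' axis, so the racemic mixture of atropisomers is taken as the goal.

Step 1
Reactants: 1 2,4-dihydroxy-6-methylbenzaldehyde (orcylaldehyde)
Product: 2 2,4-diisopropoxy-6-methylbenzaldehyde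
Conditions: 2-bromopropane (excess), K2CO3, DMF, 70 °C
Reagents that add atoms: 2-bromopropane, CC(C)Br
Why: Double Williamson etherification in hot DMF also alkylates the hydrogen-bonded 2-OH, and isopropyl ethers are chosen because they withstand BuLi, heat and SnCl4 yet leave with BCl3 in step 9, where a benzyl ether would be lost in an uncontrolled way.

Step 2
Reactants: 2 2,4-diisopropoxy-6-methylbenzaldehyde
Product: 3 2-ethynyl-1,5-diisopropoxy-3-methylbenzene
Conditions: dimethyl (1-diazo-2-oxopropyl)phosphonate, K2CO3, MeOH, rt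
Reagents that add atoms: dimethyl (1-diazo-2-oxopropyl)phosphonate, CC(=O)C(=[N+]=[N-])P(=O)(OC)OC
Why: The Seyferth–Gilbert homologation in its Ohira–Bestmann form converts aryl aldehydes, including electron-rich di-ortho-substituted ones, into terminal alkynes under mild base that leaves the ethers untouched.

Step 3
Reactants: 3 2-ethynyl-1,5-diisopropoxy-3-methylbenzene
Product: 6 {[(2,4-diisopropoxy-6-methylphenyl)ethynyl]oxy}triisopropylsilane, via lithium acetylide 4 (not isolated), via lithium ynolate 5 (not isolated)
Conditions: n-BuLi, THF, −78 °C; LiOOt-Bu (from anhydrous t-BuOOH and LiN(SiMe3)2, THF, −78 °C), −78 → 0 °C; i-Pr3SiOTf, −78 → 0 °C; Et3N-deactivated silica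
Reagents that add atoms: tert-butyl hydroperoxide, CC(C)(C)OO; triisopropylsilyl trifluoromethanesulfonate, CC(C)[Si](OS(=O)(=O)C(F)(F)F)(C(C)C)C(C)C
Why: In the Julia oxidation the lithium peroxide transfers electrophilic oxygen to the acetylide carbon to give the ynolate, and the bulky silyl triflate traps it on oxygen (silyl ynol ether) and not on carbon (silylketene).

Step 4
Reactants: 7 propyne; 8 trichloroacetyl chloride
Product: 10 4,4-dichloro-3-methylcyclobut-2-en-1-one, via dichloroketene 9 (not isolated)
Conditions: Zn–Cu couple, Et2O–DME, excess 7, 0 °C → rt, dry-ice condenser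
Reagents that add atoms: none
Why: Zinc dechlorination of 8 releases dichloroketene, and its [2+2] cycloaddition to a terminal alkyne joins the unsubstituted alkyne carbon to the ketene carbonyl carbon, so the methyl group ends at C3.

Step 5
Reactants: 10 4,4-dichloro-3-methylcyclobut-2-en-1-one
Product: 11 3-methylcyclobut-2-en-1-one
Conditions: Zn dust, AcOH, TMEDA, EtOH, 0 °C → rt; kept as a solution because of its volatility
Reagents that add atoms: none
Why: Buffered zinc reduction removes both α-chlorine atoms through zinc enolates without saturating or opening the strained enone, which is the standard way to 3-alkylcyclobutenones.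

Step 6
Reactants: 6 {[(2,4-diisopropoxy-6-methylphenyl)ethynyl]oxy}triisopropylsilane; 11 3-methylcyclobut-2-en-1-one
Product: 16 2-(2,4-diisopropoxy-6-methylphenyl)-5-methyl-3-(triisopropylsilyloxy)phenol, via vinylketene 12 (not isolated), via vinylcyclobutenone 13 (not isolated), via dienylketene 14 (not isolated), via cyclohexadienone 15 (not isolated)
Conditions: 11 (1.5 equiv), PhMe, sealed tube, 80 °C then 120 °C
Reagents that add atoms: none
Why: On heating, 11 undergoes conrotatory four-electron cleavage of its C1–C4 bond to vinylketene 12, whose ketene unit takes up the ynol ether in a [2+2] cycloaddition to give 13; this reopens to dienylketene 14, which cyclises to dienone 15 and tautomerises to phenol 16. The closest known reaction is the Danheiser benzannulation in its silyloxyalkyne form, the established route from cyclobutenones to monosilylated resorcinols. Ring A is the only ring closed, and it closes by a thermal disrotatory six-electron electrocyclisation (C8a'–C4a') after the cycloaddition has made C8a'–C8' and C7'–C6'. One regiochemical outcome is required: donation from the silyloxy oxygen makes the aryl-bearing alkyne carbon the nucleophilic end, so it attacks the ketene carbonyl carbon, which places ring B between the two oxygens and para to the methyl group. No stereocentre survives, since C4 of 13 becomes sp2, and the axis forms as a racemate. The crowded aryl–aryl bond never has to be made because it is already present in 6, and a silyl ynol ether has no β-hydrogen for retro-ene loss, so it tolerates the temperature.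

Step 7
Reactants: 16 2-(2,4-diisopropoxy-6-methylphenyl)-5-methyl-3-(triisopropylsilyloxy)phenol
Product: 18 2,4-diisopropoxy-2',6'-dimethoxy-4',6-dimethylbiphenyl, via biaryl resorcinol 17 (not isolated)
Conditions: Bu4NF, THF, 0 °C; then MeI (excess), K2CO3, DMF, 40 °C
Reagents that add atoms: iodomethane, CI
Why: Fluoride cleaves the aryl silyl ether and a double Williamson methylation follows in the same flask, which makes ring A symmetric about the C8'–C5' line so that the next step has only one kind of free position on it.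

Step 8
Reactants: 18 2,4-diisopropoxy-2',6'-dimethoxy-4',6-dimethylbiphenyl
Product: 19 1-[3-(3-acetyl-2,6-dimethoxy-4-methylphenyl)-4,6-diisopropoxy-2-methylphenyl]ethan-1-one
Conditions: AcCl, SnCl4, CH2Cl2, −20 → 0 °C
Reagents that add atoms: acetyl chloride, CC(=O)Cl
Why: In this twofold Friedel–Crafts acylation each resorcinol diether ring is attacked para to one alkoxy group and next to the methyl group (C4a' and C4a), the C8 site between two isopropoxy groups is avoided as with orcinol diethers, and each acetyl group deactivates its own ring against a second attack.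

Step 9
Reactants: 19 1-[3-(3-acetyl-2,6-dimethoxy-4-methylphenyl)-4,6-diisopropoxy-2-methylphenyl]ethan-1-one
Product: 20 1-[3-(3-acetyl-2-hydroxy-6-methoxy-4-methylphenyl)-4,6-dihydroxy-2-methylphenyl]ethan-1-one
Conditions: BCl3 (excess), CH2Cl2, −78 °C → rt; aqueous work-up
Reagents that add atoms: none
Why: In this BCl3 ether cleavage, chelation to the acetyl oxygens directs removal of the ortho C8a' methyl and C8a isopropyl groups, the secondary C7 isopropyl ether is cleaved as isopropyl aryl ethers generally are, and the non-chelated C7' methyl ether should persist, as simple aryl methyl ethers do with this reagent.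

Step 10
Reactants: 20 1-[3-(3-acetyl-2-hydroxy-6-methoxy-4-methylphenyl)-4,6-dihydroxy-2-methylphenyl]ethan-1-one
Product: 21 1-[3-(3-acetyl-2-hydroxy-6-methoxy-4-methylphenyl)-4-(benzyloxy)-6-hydroxy-2-methylphenyl]ethan-1-one
Conditions: BnBr (1.05 equiv), K2CO3, acetone, reflux
Reagents that add atoms: benzyl bromide, BrCc1ccccc1
Why: This Williamson benzylation should be selective because the two phenols hydrogen-bonded to acetyl groups are much less acidic and nucleophilic than the free C7 phenol para to the ketone, the selectivity known from 4-O-alkylation of 2,4-dihydroxyacetophenones.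

Step 11
Reactants: 21 1-[3-(3-acetyl-2-hydroxy-6-methoxy-4-methylphenyl)-4-(benzyloxy)-6-hydroxy-2-methylphenyl]ethan-1-one
Product: 23 7-(benzyloxy)-4-hydroxy-6-(4-hydroxy-7-methoxy-5-methyl-2-oxo-2H-chromen-8-yl)-5-methyl-2H-chromen-2-one, via bis(β-keto ester) 22 (not isolated)
Conditions: NaH (excess), (EtO)2CO, PhMe, 110 °C; then aq. HCl
Reagents that add atoms: diethyl carbonate, CCOC(=O)OCC
Why: A crossed Claisen condensation of each methyl ketone enolate with diethyl carbonate, followed by lactonisation onto the neighbouring phenoxide, is the classical 4-hydroxycoumarin synthesis from 2-hydroxyacetophenones, it works on 2-hydroxy-6-methylacetophenones, and the benzyl ether keeps C7 from becoming a deactivating phenoxide.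

Step 12
Reactants: 23 7-(benzyloxy)-4-hydroxy-6-(4-hydroxy-7-methoxy-5-methyl-2-oxo-2H-chromen-8-yl)-5-methyl-2H-chromen-2-one
Product: 24 7-(benzyloxy)-6-(4,7-dimethoxy-5-methyl-2-oxo-2H-chromen-8-yl)-4-methoxy-5-methyl-2H-chromen-2-one
Conditions: Me2SO4, K2CO3, acetone, reflux
Reagents that add atoms: dimethyl sulfate, COS(=O)(=O)OC
Why: O-methylation of the two vinylogous acids with the hard electrophile Me2SO4 in acetone favours the 4-methoxycoumarin over C3-methylation and over the 2-methoxychromone, as is usual for 4-hydroxy-5-methylcoumarins.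

Step 13
Reactants: 24 7-(benzyloxy)-6-(4,7-dimethoxy-5-methyl-2-oxo-2H-chromen-8-yl)-4-methoxy-5-methyl-2H-chromen-2-one
Product: 25 6-(4,7-dimethoxy-5-methyl-2-oxo-2H-chromen-8-yl)-7-hydroxy-4-methoxy-5-methyl-2H-chromen-2-one
Conditions: H2 (1 atm), Pd/C, EtOAc–MeOH, rt
Reagents that add atoms: none
Why: Hydrogenolysis of the aryl benzyl ether proceeds at atmospheric pressure, and the 4-methoxy-substituted C3=C4 bonds, being part of vinylogous carbonates, are not reduced under such mild conditions.

**Compound list**
1 | 2,4-dihydroxy-6-methylbenzaldehyde | Cc1cc(O)cc(O)c1C=O | starting material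
2 | 2,4-diisopropoxy-6-methylbenzaldehyde | Cc1cc(OC(C)C)cc(OC(C)C)c1C=O | intermediate
3 | 2-ethynyl-1,5-diisopropoxy-3-methylbenzene | C#Cc1c(C)cc(OC(C)C)cc1OC(C)C | intermediate
4 | lithium (2,4-diisopropoxy-6-methylphenyl)acetylide | [Li]C#Cc1c(C)cc(OC(C)C)cc1OC(C)C | intermediate
5 | lithium 2-(2,4-diisopropoxy-6-methylphenyl)ethynolate | [Li]OC#Cc1c(C)cc(OC(C)C)cc1OC(C)C | intermediate
6 | {[(2,4-diisopropoxy-6-methylphenyl)ethynyl]oxy}triisopropylsilane | CC(C)[Si](OC#Cc1c(C)cc(OC(C)C)cc1OC(C)C)(C(C)C)C(C)C | intermediate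
7 | propyne | CC#C | starting material
8 | trichloroacetyl chloride | ClC(=O)C(Cl)(Cl)Cl | starting material
9 | dichloroketene | ClC(Cl)=C=O | intermediate
10 | 4,4-dichloro-3-methylcyclobut-2-en-1-one | CC1=CC(=O)C1(Cl)Cl | intermediate
11 | 3-methylcyclobut-2-en-1-one | CC1=CC(=O)C1 | intermediate
12 | 3-methylbuta-1,3-dien-1-one (vinylketene) | CC(=C)C=C=O | intermediate
13 | 2-(2,4-diisopropoxy-6-methylphenyl)-4-(prop-1-en-2-yl)-3-(triisopropylsilyloxy)cyclobut-2-en-1-one (racemic) | O=C1C(c2c(C)cc(OC(C)C)cc2OC(C)C)=C(O[Si](C(C)C)(C(C)C)C(C)C)C1C(C)=C | intermediate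
14 | (3E)-2-(2,4-diisopropoxy-6-methylphenyl)-5-methyl-3-(triisopropylsilyloxy)hexa-1,3,5-trien-1-one | O=C=C(c1c(C)cc(OC(C)C)cc1OC(C)C)/C(O[Si](C(C)C)(C(C)C)C(C)C)=C\C(C)=C | intermediate
15 | 2-(2,4-diisopropoxy-6-methylphenyl)-5-methyl-3-(triisopropylsilyloxy)cyclohexa-2,4-dien-1-one | O=C1CC(C)=CC(O[Si](C(C)C)(C(C)C)C(C)C)=C1c1c(C)cc(OC(C)C)cc1OC(C)C | intermediate
16 | 2-(2,4-diisopropoxy-6-methylphenyl)-5-methyl-3-(triisopropylsilyloxy)phenol | Cc1cc(O)c(c(O[Si](C(C)C)(C(C)C)C(C)C)c1)-c1c(C)cc(OC(C)C)cc1OC(C)C | intermediate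
17 | 2-(2,4-diisopropoxy-6-methylphenyl)-5-methylbenzene-1,3-diol | Cc1cc(O)c(c(O)c1)-c1c(C)cc(OC(C)C)cc1OC(C)C | intermediate
18 | 2,4-diisopropoxy-2',6'-dimethoxy-4',6-dimethylbiphenyl | COc1cc(C)cc(OC)c1-c1c(C)cc(OC(C)C)cc1OC(C)C | intermediate
19 | 1-[3-(3-acetyl-2,6-dimethoxy-4-methylphenyl)-4,6-diisopropoxy-2-methylphenyl]ethan-1-one | COc1cc(C)c(C(C)=O)c(OC)c1-c1c(C)c(C(C)=O)c(OC(C)C)cc1OC(C)C | intermediate
20 | 1-[3-(3-acetyl-2-hydroxy-6-methoxy-4-methylphenyl)-4,6-dihydroxy-2-methylphenyl]ethan-1-one | COc1cc(C)c(C(C)=O)c(O)c1-c1c(C)c(C(C)=O)c(O)cc1O | intermediate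
21 | 1-[3-(3-acetyl-2-hydroxy-6-methoxy-4-methylphenyl)-4-(benzyloxy)-6-hydroxy-2-methylphenyl]ethan-1-one | COc1cc(C)c(C(C)=O)c(O)c1-c1c(C)c(C(C)=O)c(O)cc1OCc1ccccc1 | intermediate
22 | ethyl 3-{3-[6-(benzyloxy)-3-(3-ethoxy-3-oxopropanoyl)-4-hydroxy-2-methylphenyl]-2-hydroxy-4-methoxy-6-methylphenyl}-3-oxopropanoate | CCOC(=O)CC(=O)c1c(C)cc(OC)c(c1O)-c1c(C)c(C(=O)CC(=O)OCC)c(O)cc1OCc1ccccc1 | intermediate
23 | 7-(benzyloxy)-4-hydroxy-6-(4-hydroxy-7-methoxy-5-methyl-2-oxo-2H-chromen-8-yl)-5-methyl-2H-chromen-2-one | COc1cc(C)c2c(O)cc(=O)oc2c1-c1c(OCc3ccccc3)cc2oc(=O)cc(O)c2c1C | intermediate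
24 | 7-(benzyloxy)-6-(4,7-dimethoxy-5-methyl-2-oxo-2H-chromen-8-yl)-4-methoxy-5-methyl-2H-chromen-2-one | COc1cc(C)c2c(OC)cc(=O)oc2c1-c1c(OCc3ccccc3)cc2oc(=O)cc(OC)c2c1C | intermediate
25 | 6-(4,7-dimethoxy-5-methyl-2-oxo-2H-chromen-8-yl)-7-hydroxy-4-methoxy-5-methyl-2H-chromen-2-one | COc1cc(C)c2c(OC)cc(=O)oc2c1-c1c(O)cc2oc(=O)cc(OC)c2c1C | target

Total step count: 13. Longest linear sequence: 11 steps (steps 1–3 and 6–13).

**Steps most likely to fail**

1. Step 6. The di-ortho-substituted aryl group may slow the ketene–alkyne cycloaddition. The vinylketene would then be lost to self-condensation and to acylation of the phenol already formed. The fallback keeps the same three bonds but makes the vinylketene at room temperature by photochemical Wolff rearrangement, the diazo ketone version of the same benzannulation. Commercial 3-methylbut-3-en-2-one is trifluoroacetylated (LiN(SiMe3)2, CF3CO2CH2CF3, THF, −78 °C) to 1,1,1-trifluoro-5-methylhex-5-ene-2,4-dione F1. Diazo transfer (MsN3, Et3N, H2O, MeCN) then gives 1-diazo-3-methylbut-3-en-2-one F2. Irradiation of F2 with 6 in CH2Cl2 produces 12 without heat, so adduct 13 can build up, and a later thermolysis in toluene completes the cascade. This fallback sets out from 6 and comes back to the route at 16.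

2. Step 3. Oxygen transfer from the peroxide to the hindered, electron-rich acetylide may stall, leaving alkyne that cannot be separated from the sensitive ynol ether without hydrolysis. The fallback reaches the ynolate by skeletal rearrangement instead of oxidation. LiCHBr2 (CH2Br2, LDA, THF, −78 °C) is added to aldehyde 2 to give 2,2-dibromo-1-(2,4-diisopropoxy-6-methylphenyl)ethan-1-ol F3. Dess–Martin oxidation of F3 gives 2,2-dibromo-1-(2,4-diisopropoxy-6-methylphenyl)ethan-1-one F4. Treatment of F4 with LiN(SiMe3)2 and then n-BuLi (−78 °C → rt) triggers the Kowalski-type 1,2-aryl shift, which the electron-rich aryl group favours. The ynolate is silylated as in step 3. This fallback sets out from 2 and comes back to the route at 5.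

3. Step 8. The Lewis acid may strip isopropyl groups before both acylations are complete, so that freed phenols are O-acetylated and misdirect the second substitution. Attack at C8 is a further possible leak. The fallback builds the acetyl groups in stages without a strong Lewis acid. Twofold Vilsmeier–Haack formylation of 18 (POCl3, DMF, 0 → 60 °C) gives 3-(3-formyl-2,6-dimethoxy-4-methylphenyl)-4,6-diisopropoxy-2-methylbenzaldehyde F5. Addition of MeMgBr (THF, 0 °C) gives 1-{3-[3-(1-hydroxyethyl)-2,6-dimethoxy-4-methylphenyl]-4,6-diisopropoxy-2-methylphenyl}ethan-1-ol F6 as a mixture of diastereomers. Dess–Martin oxidation of F6 gives the diketone. This fallback sets out from 18 and comes back to the route at 19.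

**Further compounds**
F1 | step 6 | 1,1,1-trifluoro-5-methylhex-5-ene-2,4-dione | C=C(C)C(=O)CC(=O)C(F)(F)F
F2 | step 6 | 1-diazo-3-methylbut-3-en-2-one | C=C(C)C(=O)C=[N+]=[N-]
F3 | step 3 | 2,2-dibromo-1-(2,4-diisopropoxy-6-methylphenyl)ethan-1-ol (racemic) | OC(C(Br)Br)c1c(C)cc(OC(C)C)cc1OC(C)C
F4 | step 3 | 2,2-dibromo-1-(2,4-diisopropoxy-6-methylphenyl)ethan-1-one | O=C(C(Br)Br)c1c(C)cc(OC(C)C)cc1OC(C)C
F5 | step 8 | 3-(3-formyl-2,6-dimethoxy-4-methylphenyl)-4,6-diisopropoxy-2-methylbenzaldehyde | COc1cc(C)c(C=O)c(OC)c1-c1c(C)c(C=O)c(OC(C)C)cc1OC(C)C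
F6 | step 8 | 1-{3-[3-(1-hydroxyethyl)-2,6-dimethoxy-4-methylphenyl]-4,6-diisopropoxy-2-methylphenyl}ethan-1-ol (mixture of diastereomers) | COc1cc(C)c(C(C)O)c(OC)c1-c1c(C)c(C(C)O)c(OC(C)C)cc1OC(C)C
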